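**Plan**

1. Labdane numbering is used: the target is an ent-labdane, a trans-decalin with quaternary C4 (CH3 and an axial CH2OAc cis to the C10 methyl), C5–H, C9 bearing the side chain, a C8=C17 methylidene, and a C13=C14 enoic acid with C12 cis to CO2H.
2. Cuts, in retrosynthetic order: both acetates; C12–C13 (sp3–sp2 Negishi coupling of the decalin with a (Z)-β-iodo enoate, fragment 2); C3–H back to C3–OH (a helper oxygen); then C4–C5 together with C9–C10, back to an acyclic (2S,3R)-epoxy (Z)-allylsilane.
3. Enabling feature: C4, C5=C10 and C9=C8(–C17) form a head-to-tail 1,5-diene array. A cation at C4 is placed for capture by the C5=C10 π bond (ring A), the resulting C10 cation for capture by C9 of a C8=C9 allylsilane (ring B), and the C8=C17 methylidene marks where silicon leaves.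
4. Forward order: chain assembly (C5=C10 by carboalumination, C8=C9 allylsilane by nickel ring-opening of a dihydrofuran, C3=C4 by Still–Gennari olefination), Sharpless epoxide, ring A and ring B in one operation, C3 deoxygenation, side-chain coupling, deprotection, acetylation.
5. Stereochemistry: absolute configuration from Sharpless epoxidation with L-(+)-diethyl tartrate; C4 by inversion at the oxirane; C5, C10 and C9 from the E/Z alkene geometries through chair transition states; C13=C14 from a stereoretentive coupling.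

Key step: step 12

**Route**

Step 1
Reactants: 1 tert-butyldimethyl(pent-4-yn-1-yloxy)silane
Product: 4 (E)-7-[(tert-butyldimethylsilyl)oxy]-4-methylhept-3-en-1-ol, via alkenyldimethylalane 2 (not isolated), via lithium alkenylalanate 3 (not isolated)
Conditions: Me3Al, Cp2ZrCl2 (cat.), CH2Cl2, 0 °C to rt; volatiles removed; n-BuLi, hexane/THF, −78 to 0 °C; oxirane, THF, −30 °C to rt; aqueous work-up
Reagents that add atoms: trimethylaluminium C[Al](C)C; oxirane C1CO1
Why: Negishi carboalumination adds CH3 and Al cis across the terminal alkyne with Al on the terminal carbon, and the derived alanate opens oxirane with retention of alkene geometry, so the (E)-C5=C10 alkene and the C7 alcohol should form together.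

Step 2
Reactants: 4 (E)-7-[(tert-butyldimethylsilyl)oxy]-4-methylhept-3-en-1-ol
Product: 5 (E)-tert-butyl[(7-iodo-4-methylhept-4-en-1-yl)oxy]dimethylsilane
Conditions: PPh3, I2, imidazole, CH2Cl2, 0 °C
Reagents that add atoms: iodine II
Why: Appel-type iodination converts the primary alcohol into the iodide by SN2 displacement of an alkoxyphosphonium ion under buffered conditions that leave the silyl ether and the alkene untouched.

Step 3
Reactants: 5 (E)-tert-butyl[(7-iodo-4-methylhept-4-en-1-yl)oxy]dimethylsilane; 6 2,3-dihydrofuran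
Product: 8 (E)-tert-butyl{[7-(4,5-dihydrofuran-2-yl)-4-methylhept-4-en-1-yl]oxy}dimethylsilane, via 5-lithio-2,3-dihydrofuran 7 (not isolated)
Conditions: 6, t-BuLi, THF, −78 to 0 °C; then 5, THF, −30 °C to rt; filtration through basic alumina
Reagents that add atoms: none
Why: α-lithiation of the cyclic enol ether followed by SN2 alkylation of the vinyllithium with a primary iodide is a standard entry to 5-alkyl-2,3-dihydrofurans, the low temperature keeping E2 loss from the homoallylic iodide in check.

Step 4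
Reactants: 8 (E)-tert-butyl{[7-(4,5-dihydrofuran-2-yl)-4-methylhept-4-en-1-yl]oxy}dimethylsilane
Product: 9 (3Z,7E)-11-[(tert-butyldimethylsilyl)oxy]-8-methyl-4-[(trimethylsilyl)methyl]undeca-3,7-dien-1-ol
Conditions: Me3SiCH2MgCl, NiCl2(PPh3)2 (cat.), toluene/Et2O, reflux; aqueous NH4Cl
Reagents that add atoms: (trimethylsilyl)methylmagnesium chloride C[Si](C)(C)C[Mg]Cl
Why: Nickel-catalysed Kumada-type coupling of a Grignard reagent without β-hydrogens into the enol ether C–O bond proceeds with retention at the sp2 carbon, so the silylmethyl group takes the place of the ring oxygen cis to the hydroxyethyl arm and the (Z)-allylsilane and the C12 alcohol arise in one operation.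

Step 5
Reactants: 9 (3Z,7E)-11-[(tert-butyldimethylsilyl)oxy]-8-methyl-4-[(trimethylsilyl)methyl]undeca-3,7-dien-1-ol
Product: 10 tert-butyl({(4E,8Z)-11-chloro-4-methyl-8-[(trimethylsilyl)methyl]undeca-4,8-dien-1-yl}oxy)dimethylsilane
Conditions: PPh3, CCl4, CH2Cl2, 40 °C
Reagents that add atoms: tetrachloromethane ClC(Cl)(Cl)Cl
Why: Appel chlorination under neutral conditions spares the allylsilane and gives a primary chloride that should be inert through step 14, where a bromide or iodide would be reduced by the tin hydride.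

Step 6
Reactants: 10 tert-butyl({(4E,8Z)-11-chloro-4-methyl-8-[(trimethylsilyl)methyl]undeca-4,8-dien-1-yl}oxy)dimethylsilane
Product: 11 (4E,8Z)-11-chloro-4-methyl-8-[(trimethylsilyl)methyl]undeca-4,8-dien-1-ol
Conditions: AcOH/THF/H2O (3:1:1), rt
Reagents that add atoms: none
Why: Acid-catalysed hydrolysis of a primary silyl ether in aqueous acetic acid is mild enough that protodesilylation of the trisubstituted allylsilane should not compete.

Step 7
Reactants: 11 (4E,8Z)-11-chloro-4-methyl-8-[(trimethylsilyl)methyl]undeca-4,8-dien-1-ol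
Product: 12 (4E,8Z)-11-chloro-4-methyl-8-[(trimethylsilyl)methyl]undeca-4,8-dienal
Conditions: Dess–Martin periodinane, CH2Cl2, 0 °C to rt
Reagents that add atoms: none
Why: Dess–Martin oxidation takes the primary alcohol to the aldehyde without over-oxidation and without an electrophile that would attack the allylsilane.

Step 8
Reactants: 12 (4E,8Z)-11-chloro-4-methyl-8-[(trimethylsilyl)methyl]undeca-4,8-dienal
Product: 13 ethyl (2Z,6E,10Z)-13-chloro-2,6-dimethyl-10-[(trimethylsilyl)methyl]trideca-2,6,10-trienoate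
Conditions: ethyl 2-[bis(2,2,2-trifluoroethoxy)phosphoryl]propanoate, KN(SiMe3)2, 18-crown-6, THF, −78 °C
Reagents that add atoms: ethyl 2-[bis(2,2,2-trifluoroethoxy)phosphoryl]propanoate CCOC(=O)C(C)P(=O)(OCC(F)(F)F)OCC(F)(F)F
Why: Still–Gennari olefination, in which fast irreversible collapse of the electron-poor phosphonate adduct gives the kinetic (Z)-trisubstituted enoate, places the future C19 carbon cis to the chain as the cyclisation requires.

Step 9
Reactants: 13 ethyl (2Z,6E,10Z)-13-chloro-2,6-dimethyl-10-[(trimethylsilyl)methyl]trideca-2,6,10-trienoate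
Product: 14 (2Z,6E,10Z)-13-chloro-2,6-dimethyl-10-[(trimethylsilyl)methyl]trideca-2,6,10-trien-1-ol
Conditions: iBu2AlH, CH2Cl2, −78 °C; Rochelle salt work-up
Reagents that add atoms: none
Why: 1,2-Reduction of the conjugated ester with iBu2AlH at low temperature gives the allylic alcohol with the (Z) geometry intact and does not touch the alkyl chloride or the allylsilane.

Step 10
Reactants: 14 (2Z,6E,10Z)-13-chloro-2,6-dimethyl-10-[(trimethylsilyl)methyl]trideca-2,6,10-trien-1-ol
Product: 15 {(2S,3R)-3-[(3E,7Z)-10-chloro-3-methyl-7-[(trimethylsilyl)methyl]deca-3,7-dien-1-yl]-2-methyloxiran-2-yl}methanol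
Conditions: Ti(OiPr)4 (cat.), L-(+)-diethyl tartrate (cat.), t-BuOOH, 4 Å molecular sieves, CH2Cl2, −20 °C
Reagents that add atoms: tert-butyl hydroperoxide CC(C)(C)OO
Why: Sharpless asymmetric epoxidation is directed by the hydroxyl group to the allylic C3=C4 alkene alone, and L-(+)-diethyl tartrate should deliver oxygen to the face that gives the (2S,3R) cis-epoxide, which fixes the absolute configuration of the whole decalin.

Step 11
Reactants: 15 {(2S,3R)-3-[(3E,7Z)-10-chloro-3-methyl-7-[(trimethylsilyl)methyl]deca-3,7-dien-1-yl]-2-methyloxiran-2-yl}methanol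
Product: 16 tert-butyl({(2S,3R)-3-[(3E,7Z)-10-chloro-3-methyl-7-[(trimethylsilyl)methyl]deca-3,7-dien-1-yl]-2-methyloxiran-2-yl}methoxy)dimethylsilane
Conditions: t-BuMe2SiCl, imidazole, DMF, 0 °C to rt
Reagents that add atoms: tert-butyldimethylsilyl chloride CC(C)(C)[Si](C)(C)Cl
Why: Silylation of the primary alcohol is routine, and a silyl ether is chosen over the final acetate because an ester carbonyl next to the oxirane would compete as an internal nucleophile in step 12.

Step 12
Reactants: 16 tert-butyl({(2S,3R)-3-[(3E,7Z)-10-chloro-3-methyl-7-[(trimethylsilyl)methyl]deca-3,7-dien-1-yl]-2-methyloxiran-2-yl}methoxy)dimethylsilane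
Product: 17 (1R,2R,4aS,5R,8aS)-1-{[(tert-butyldimethylsilyl)oxy]methyl}-5-(2-chloroethyl)-1,4a-dimethyl-6-methylidenedecahydronaphthalen-2-ol
Conditions: MeAlCl2, CH2Cl2 (high dilution), −78 °C; Et3N/MeOH quench, then aqueous Rochelle salt
Reagents that add atoms: none
Why: MeAlCl2 coordinates the oxirane oxygen and the C5=C10 π bond attacks the tertiary oxirane carbon C4 anti to the breaking C4–O bond, forming the C4–C5 bond and ring A (6-endo opening of the epoxide and 6-endo-trig on the alkene, both oxirane carbons and both alkene carbons ending in the ring); the tertiary C10 cation is then captured by C9 of the C8=C9 allylsilane (6-endo-trig, ring B, C9–C10 bond) and the β-silyl cation at C8 loses the silyl group to chloride, which places the alkene at C8=C17 only. The closest known reaction type is the Lewis acid-promoted epoxy-polyene cyclisation terminated by an allylsilane, as used for 3-hydroxylated drimane and labdane skeletons. C4 is set by inversion at the oxirane carbon, so the CH2OSi group that was cis to the chain in the epoxide becomes axial and cis to the C10 methyl. C5 and C10 are set by anti addition across the (E)-C5=C10 alkene in a chair transition state (trans ring fusion), C9 by the (Z)-allylsilane geometry in the second chair (C11 equatorial, cis to C20), and the absolute sense of all four by the C3–O bond of the Sharpless epoxide, which must lie equatorial and antiperiplanar to the new C4–C5 bond. The step needs opening at C4 and not at C3 (secured by the tertiary character of C4 and by a six-membered chair over a five-membered alternative), chair–chair folding (secured by the defined trisubstituted alkene geometries), and a proton-free medium so that neither the allylsilane nor the new methylidene is protonated (MeAlCl2 destroys adventitious acid as methane, with low temperature and dilution).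

Step 13
Reactants: 17 (1R,2R,4aS,5R,8aS)-1-{[(tert-butyldimethylsilyl)oxy]methyl}-5-(2-chloroethyl)-1,4a-dimethyl-6-methylidenedecahydronaphthalen-2-ol
Product: 18 O-[(1R,2R,4aS,5R,8aS)-1-{[(tert-butyldimethylsilyl)oxy]methyl}-5-(2-chloroethyl)-1,4a-dimethyl-6-methylidenedecahydronaphthalen-2-yl] O-phenyl carbonothioate
Conditions: PhOC(S)Cl, pyridine, DMAP (cat.), CH2Cl2, rt to 40 °C
Reagents that add atoms: O-phenyl chlorothionoformate S=C(Cl)Oc1ccccc1
Why: Thioacylation of the hindered secondary alcohol under non-basic conditions is the first stage of a Barton–McCombie deoxygenation and avoids an alkoxide that could draw the silyl group across from the C19 oxygen.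

Step 14
Reactants: 18 O-[(1R,2R,4aS,5R,8aS)-1-{[(tert-butyldimethylsilyl)oxy]methyl}-5-(2-chloroethyl)-1,4a-dimethyl-6-methylidenedecahydronaphthalen-2-yl] O-phenyl carbonothioate
Product: 19 tert-butyl{[(1R,4aS,5R,8aS)-5-(2-chloroethyl)-1,4a-dimethyl-6-methylidenedecahydronaphthalen-1-yl]methoxy}dimethylsilane
Conditions: Bu3SnH, AIBN (cat.), toluene, 100 °C
Reagents that add atoms: none
Why: Barton–McCombie radical deoxygenation removes the helper oxygen at C3 through a secondary radical that has no alkene within reach, the thionocarbonate reacting with stannyl radicals far faster than the primary chloride.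

Step 15
Reactants: 19 tert-butyl{[(1R,4aS,5R,8aS)-5-(2-chloroethyl)-1,4a-dimethyl-6-methylidenedecahydronaphthalen-1-yl]methoxy}dimethylsilane
Product: 20 tert-butyl{[(1R,4aS,5R,8aS)-5-(2-iodoethyl)-1,4a-dimethyl-6-methylidenedecahydronaphthalen-1-yl]methoxy}dimethylsilane
Conditions: NaI, butan-2-one, reflux
Reagents that add atoms: sodium iodide [Na+].[I-]
Why: Finkelstein exchange at the unhindered primary carbon is driven by precipitation of sodium chloride and delivers the iodide needed for zinc insertion.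

Step 16
Reactants: 21 tert-butyldiphenyl(prop-2-yn-1-yloxy)silane
Product: 23 methyl 4-[(tert-butyldiphenylsilyl)oxy]but-2-ynoate, via lithium acetylide 22 (not isolated)
Conditions: n-BuLi, THF, −78 °C; then ClCO2Me, −78 °C to 0 °C
Reagents that add atoms: methyl chloroformate COC(=O)Cl
Why: Acylation of a lithium acetylide with a chloroformate is the standard route to 2-alkynoates and brings in C15 of fragment 2.

Step 17
Reactants: 23 methyl 4-[(tert-butyldiphenylsilyl)oxy]but-2-ynoate
Product: 24 methyl (2Z)-4-[(tert-butyldiphenylsilyl)oxy]-3-iodobut-2-enoate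
Conditions: LiI, AcOH, MeCN, 70 °C
Reagents that add atoms: lithium iodide [Li+].[I-]
Why: Conjugate hydroiodination of the ynoate, in which iodide adds to the β-carbon and the allenolate is protonated anti, should give the kinetic (Z)-β-iodo enoate with iodine cis to the ester.

Step 18
Reactants: 20 tert-butyl{[(1R,4aS,5R,8aS)-5-(2-iodoethyl)-1,4a-dimethyl-6-methylidenedecahydronaphthalen-1-yl]methoxy}dimethylsilane; 24 methyl (2Z)-4-[(tert-butyldiphenylsilyl)oxy]-3-iodobut-2-enoate
Product: 26 methyl (2E)-3-{[(tert-butyldiphenylsilyl)oxy]methyl}-5-[(1R,4aS,5R,8aS)-5-{[(tert-butyldimethylsilyl)oxy]methyl}-5,8a-dimethyl-2-methylidenedecahydronaphthalen-1-yl]pent-2-enoate, via alkylzinc iodide 25 (not isolated)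
Conditions: 20, Zn dust (activated), LiCl, THF, 40 °C; then 24, Pd2(dba)3 (cat.), tri(2-furyl)phosphine, THF, rt
Reagents that add atoms: none
Why: Negishi coupling of the primary alkylzinc iodide with the β-iodo enoate proceeds with retention at the vinyl carbon, so C12 ends cis to the ester, which is the geometry of the target.

Step 19
Reactants: 26 methyl (2E)-3-{[(tert-butyldiphenylsilyl)oxy]methyl}-5-[(1R,4aS,5R,8aS)-5-{[(tert-butyldimethylsilyl)oxy]methyl}-5,8a-dimethyl-2-methylidenedecahydronaphthalen-1-yl]pent-2-enoate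
Product: 28 (2E)-3-(hydroxymethyl)-5-[(1R,4aS,5R,8aS)-5-(hydroxymethyl)-5,8a-dimethyl-2-methylidenedecahydronaphthalen-1-yl]pent-2-enoic acid, via diol methyl ester 27 (not isolated)
Conditions: Bu4NF, THF, 45 °C; then LiOH, H2O/MeOH, rt; dilute HCl to pH 3 at 0 °C
Reagents that add atoms: lithium hydroxide [Li+].[OH-]
Why: Fluoride-mediated cleavage of both silyl ethers followed by saponification of the methyl ester frees the diol acid, which cannot lactonise because the hydroxymethyl group is trans to the carboxyl group.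

Step 20
Reactants: 28 (2E)-3-(hydroxymethyl)-5-[(1R,4aS,5R,8aS)-5-(hydroxymethyl)-5,8a-dimethyl-2-methylidenedecahydronaphthalen-1-yl]pent-2-enoic acid
Product: 29 (2E)-3-(acetoxymethyl)-5-[(1R,4aS,5R,8aS)-5-(acetoxymethyl)-5,8a-dimethyl-2-methylidenedecahydronaphthalen-1-yl]pent-2-enoic acid
Conditions: Ac2O, pyridine, DMAP (cat.), CH2Cl2, rt; then H2O, rt
Reagents that add atoms: acetic anhydride CC(=O)OC(C)=O
Why: DMAP-catalysed acetylation esterifies both primary alcohols, including the hindered axial one at C19, and the mixed anhydride formed at the carboxyl group is hydrolysed back to the acid by water.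

**Compound list**

1 | tert-butyldimethyl(pent-4-yn-1-yloxy)silane | C#CCCCO[Si](C)(C)C(C)(C)C | starting material
2 | (E)-{5-[(tert-butyldimethylsilyl)oxy]-2-methylpent-1-en-1-yl}dimethylalane | CC(C)(C)[Si](C)(C)OCCC/C(C)=C/[Al](C)C | intermediate
3 | lithium (E)-butyl{5-[(tert-butyldimethylsilyl)oxy]-2-methylpent-1-en-1-yl}dimethylalanate | [Li+].CCCC[Al-](C)(C)/C=C(\C)CCCO[Si](C)(C)C(C)(C)C | intermediate
4 | (E)-7-[(tert-butyldimethylsilyl)oxy]-4-methylhept-3-en-1-ol | CC(C)(C)[Si](C)(C)OCCC/C(C)=C/CCO | intermediate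
5 | (E)-tert-butyl[(7-iodo-4-methylhept-4-en-1-yl)oxy]dimethylsilane | CC(C)(C)[Si](C)(C)OCCC/C(C)=C/CCI | intermediate
6 | 2,3-dihydrofuran | C1=COCC1 | starting material
7 | 5-lithio-2,3-dihydrofuran | [Li]C1=CCCO1 | intermediate
8 | (E)-tert-butyl{[7-(4,5-dihydrofuran-2-yl)-4-methylhept-4-en-1-yl]oxy}dimethylsilane | CC(C)(C)[Si](C)(C)OCCC/C(C)=C/CCC1=CCCO1 | intermediate
9 | (3Z,7E)-11-[(tert-butyldimethylsilyl)oxy]-8-methyl-4-[(trimethylsilyl)methyl]undeca-3,7-dien-1-ol | CC(C)(C)[Si](C)(C)OCCC/C(C)=C/CC/C(C[Si](C)(C)C)=C/CCO | intermediate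
10 | tert-butyl({(4E,8Z)-11-chloro-4-methyl-8-[(trimethylsilyl)methyl]undeca-4,8-dien-1-yl}oxy)dimethylsilane | CC(C)(C)[Si](C)(C)OCCC/C(C)=C/CC/C(C[Si](C)(C)C)=C/CCCl | intermediate
11 | (4E,8Z)-11-chloro-4-methyl-8-[(trimethylsilyl)methyl]undeca-4,8-dien-1-ol | OCCC/C(C)=C/CC/C(C[Si](C)(C)C)=C/CCCl | intermediate
12 | (4E,8Z)-11-chloro-4-methyl-8-[(trimethylsilyl)methyl]undeca-4,8-dienal | O=CCC/C(C)=C/CC/C(C[Si](C)(C)C)=C/CCCl | intermediate
13 | ethyl (2Z,6E,10Z)-13-chloro-2,6-dimethyl-10-[(trimethylsilyl)methyl]trideca-2,6,10-trienoate | CCOC(=O)/C(C)=C\CC/C(C)=C/CC/C(C[Si](C)(C)C)=C/CCCl | intermediate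
14 | (2Z,6E,10Z)-13-chloro-2,6-dimethyl-10-[(trimethylsilyl)methyl]trideca-2,6,10-trien-1-ol | OC/C(C)=C\CC/C(C)=C/CC/C(C[Si](C)(C)C)=C/CCCl | intermediate
15 | {(2S,3R)-3-[(3E,7Z)-10-chloro-3-methyl-7-[(trimethylsilyl)methyl]deca-3,7-dien-1-yl]-2-methyloxiran-2-yl}methanol | OC[C@]1(C)O[C@@H]1CC/C(C)=C/CC/C(C[Si](C)(C)C)=C/CCCl | intermediate
16 | tert-butyl({(2S,3R)-3-[(3E,7Z)-10-chloro-3-methyl-7-[(trimethylsilyl)methyl]deca-3,7-dien-1-yl]-2-methyloxiran-2-yl}methoxy)dimethylsilane | CC(C)(C)[Si](C)(C)OC[C@]1(C)O[C@@H]1CC/C(C)=C/CC/C(C[Si](C)(C)C)=C/CCCl | intermediate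
17 | (1R,2R,4aS,5R,8aS)-1-{[(tert-butyldimethylsilyl)oxy]methyl}-5-(2-chloroethyl)-1,4a-dimethyl-6-methylidenedecahydronaphthalen-2-ol | C=C1CC[C@@H]2[C@](C)(CO[Si](C)(C)C(C)(C)C)[C@H](O)CC[C@@]2(C)[C@@H]1CCCl | intermediate
18 | O-[(1R,2R,4aS,5R,8aS)-1-{[(tert-butyldimethylsilyl)oxy]methyl}-5-(2-chloroethyl)-1,4a-dimethyl-6-methylidenedecahydronaphthalen-2-yl] O-phenyl carbonothioate | C=C1CC[C@@H]2[C@](C)(CO[Si](C)(C)C(C)(C)C)[C@H](OC(=S)Oc3ccccc3)CC[C@@]2(C)[C@@H]1CCCl | intermediate
19 | tert-butyl{[(1R,4aS,5R,8aS)-5-(2-chloroethyl)-1,4a-dimethyl-6-methylidenedecahydronaphthalen-1-yl]methoxy}dimethylsilane | C=C1CC[C@@H]2[C@](C)(CO[Si](C)(C)C(C)(C)C)CCC[C@@]2(C)[C@@H]1CCCl | intermediate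
20 | tert-butyl{[(1R,4aS,5R,8aS)-5-(2-iodoethyl)-1,4a-dimethyl-6-methylidenedecahydronaphthalen-1-yl]methoxy}dimethylsilane | C=C1CC[C@@H]2[C@](C)(CO[Si](C)(C)C(C)(C)C)CCC[C@@]2(C)[C@@H]1CCI | intermediate
21 | tert-butyldiphenyl(prop-2-yn-1-yloxy)silane | C#CCO[Si](c1ccccc1)(c1ccccc1)C(C)(C)C | starting material
22 | lithium 3-[(tert-butyldiphenylsilyl)oxy]prop-1-yn-1-ide | [Li]C#CCO[Si](c1ccccc1)(c1ccccc1)C(C)(C)C | intermediate
23 | methyl 4-[(tert-butyldiphenylsilyl)oxy]but-2-ynoate | COC(=O)C#CCO[Si](c1ccccc1)(c1ccccc1)C(C)(C)C | intermediate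
24 | methyl (2Z)-4-[(tert-butyldiphenylsilyl)oxy]-3-iodobut-2-enoate | COC(=O)/C=C(\I)CO[Si](c1ccccc1)(c1ccccc1)C(C)(C)C | intermediate
25 | {2-[(1R,4aS,5R,8aS)-5-{[(tert-butyldimethylsilyl)oxy]methyl}-5,8a-dimethyl-2-methylidenedecahydronaphthalen-1-yl]ethyl}zinc iodide | C=C1CC[C@@H]2[C@](C)(CO[Si](C)(C)C(C)(C)C)CCC[C@@]2(C)[C@@H]1CC[Zn]I | intermediate
26 | methyl (2E)-3-{[(tert-butyldiphenylsilyl)oxy]methyl}-5-[(1R,4aS,5R,8aS)-5-{[(tert-butyldimethylsilyl)oxy]methyl}-5,8a-dimethyl-2-methylidenedecahydronaphthalen-1-yl]pent-2-enoate | C=C1CC[C@@H]2[C@](C)(CO[Si](C)(C)C(C)(C)C)CCC[C@@]2(C)[C@@H]1CC/C(=C\C(=O)OC)CO[Si](c1ccccc1)(c1ccccc1)C(C)(C)C | intermediate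
27 | methyl (2E)-3-(hydroxymethyl)-5-[(1R,4aS,5R,8aS)-5-(hydroxymethyl)-5,8a-dimethyl-2-methylidenedecahydronaphthalen-1-yl]pent-2-enoate | C=C1CC[C@@H]2[C@](C)(CO)CCC[C@@]2(C)[C@@H]1CC/C(=C\C(=O)OC)CO | intermediate
28 | (2E)-3-(hydroxymethyl)-5-[(1R,4aS,5R,8aS)-5-(hydroxymethyl)-5,8a-dimethyl-2-methylidenedecahydronaphthalen-1-yl]pent-2-enoic acid | C=C1CC[C@@H]2[C@](C)(CO)CCC[C@@]2(C)[C@@H]1CC/C(=C\C(=O)O)CO | intermediate
29 | (2E)-3-(acetoxymethyl)-5-[(1R,4aS,5R,8aS)-5-(acetoxymethyl)-5,8a-dimethyl-2-methylidenedecahydronaphthalen-1-yl]pent-2-enoic acid | C=C1CC[C@@H]2[C@](C)(COC(C)=O)CCC[C@@]2(C)[C@@H]1CC/C(=C\C(=O)O)COC(C)=O | target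

**Step count and risks**

Total steps: 20. Longest linear sequence: 18 (steps 1 to 15, then 18 to 20); fragment 2 takes steps 16 and 17.

Step 12. The oxirane may ionise without help from the C5=C10 alkene, because the silyloxy group on C19 withdraws electron density from C4. This would show as a 1,2-hydride shift to a C3 ketone, capture of the C10 cation by the C3 oxygen after ring A has closed, or arrest after the first ring.

Step 4. Insertion of zerovalent nickel into the enol ether C–O bond may be slow with the bulky silylmethyl Grignard reagent, leaving time for hydrolysis of the enol ether or erosion of the alkene geometry; E2 loss in step 3 would hurt the same stage. The fallback builds the allylsilane from an alkyne, setting out from 5 and returning at 9. Alkylation of dilithiated but-3-yn-1-ol (n-BuLi, THF/DMPU) with 5 would give the alkynol (E)-11-[(tert-butyldimethylsilyl)oxy]-8-methylundec-7-en-3-yn-1-ol F1. Hydroxyl-directed trans-hydroalumination with NaAlH2(OCH2CH2OMe)2 followed by iodine would place iodine on the distal alkyne carbon cis to the hydroxyethyl arm and give the vinyl iodide (3Z,7E)-11-[(tert-butyldimethylsilyl)oxy]-4-iodo-8-methylundeca-3,7-dien-1-ol F2. Stereoretentive Kumada coupling with Me3SiCH2MgCl and Pd(PPh3)4 would give 9.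

Step 18. The alkylzinc reagent may be protonated, the alkylpalladium intermediate may undergo β-hydride elimination, or the β-iodo enoate may isomerise on palladium, which would cost yield and C13=C14 geometry. The fallback forms C13=C14 by carbonyl olefination, setting out from 20 and returning at 26. Iodine–lithium exchange on 20 with t-BuLi (Et2O/pentane, −78 °C) would give the alkyllithium {2-[(1R,4aS,5R,8aS)-5-{[(tert-butyldimethylsilyl)oxy]methyl}-5,8a-dimethyl-2-methylidenedecahydronaphthalen-1-yl]ethyl}lithium F3. Acylation with N-methoxy-N-methyl-2-[(tert-butyldiphenylsilyl)oxy]acetamide would give the ketone 1-[(tert-butyldiphenylsilyl)oxy]-4-[(1R,4aS,5R,8aS)-5-{[(tert-butyldimethylsilyl)oxy]methyl}-5,8a-dimethyl-2-methylidenedecahydronaphthalen-1-yl]butan-2-one F4. Wittig reaction with Ph3P=CHCO2Me in toluene at 90 °C, where α-oxygenated ketones place the ester trans to the oxygenated carbon, would give 26.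

**Further compounds**

F1 | step 4 | (E)-11-[(tert-butyldimethylsilyl)oxy]-8-methylundec-7-en-3-yn-1-ol | CC(C)(C)[Si](C)(C)OCCC/C(C)=C/CCC#CCCO
F2 | step 4 | (3Z,7E)-11-[(tert-butyldimethylsilyl)oxy]-4-iodo-8-methylundeca-3,7-dien-1-ol | CC(C)(C)[Si](C)(C)OCCC/C(C)=C/CC/C(I)=C/CCO
F3 | step 18 | {2-[(1R,4aS,5R,8aS)-5-{[(tert-butyldimethylsilyl)oxy]methyl}-5,8a-dimethyl-2-methylidenedecahydronaphthalen-1-yl]ethyl}lithium | C=C1CC[C@@H]2[C@](C)(CO[Si](C)(C)C(C)(C)C)CCC[C@@]2(C)[C@@H]1CC[Li]
F4 | step 18 | 1-[(tert-butyldiphenylsilyl)oxy]-4-[(1R,4aS,5R,8aS)-5-{[(tert-butyldimethylsilyl)oxy]methyl}-5,8a-dimethyl-2-methylidenedecahydronaphthalen-1-yl]butan-2-one | C=C1CC[C@@H]2[C@](C)(CO[Si](C)(C)C(C)(C)C)CCC[C@@]2(C)[C@@H]1CCC(=O)CO[Si](c1ccccc1)(c1ccccc1)C(C)(C)C
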